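I decide to count how many turns the shuttle through D makes while E lives, and to let that count place each flask between two versions I can solve in the head.

| flask | J | E | L | time |
|---|---|---|---|---|
| south | 0.050 M | 1.50 equiv | 0.050 M | 12 min |
| west | 0.050 M | 2.00 equiv | 0.050 M | 12 min |
| east | 0.050 M | 3.00 equiv | 0.050 M | 12 min |
| north | 0.050 M | 5.00 equiv | 0.050 M | 12 min |

    E → X (k1 = 0.0025 /s)
    E + L → E.L (k2 = 0.044 /M/s)
    L ⇌ D (K6 = 0.32, k6 = 0.0032 /s)
    2 E → E2 (k4 = 0.038 /M/s)
    E + J → E.J (k5 = 0.075 /M/s)
    J ⇌ D (K6 = 0.32, k6 = 0.0032 /s)

- excess of E.J over E.L at the end for south, west, east, north, in this order
- how that number moves from the first to the last of them (falls all the way / rises all the way / hardly changes / falls, then rises / rises, then falls)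

- E is single-handed; J and L are mirror images of each other, charged as a racemate, each of them at the stated concentration
- where a step has two of a species, its rate is k times that concentration squared, and two are used at each turn
- an excess is the difference of the two amounts in percent of their sum
- "hardly changes" means that all values lie within two and a half points (for a concentration: within two and a half percent of the largest)
- run time (south): 12 min
- the handed part of E does not stay in what it makes, so the products of the two hands are mirror images too

1. D feeds J and L alike, so the shuttle J ⇌ D ⇌ L by itself shrinks the difference between J and L with first-order constant 0.0032 /s.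

2. In the instant version, J and L stay equal. E.J and E.L then form in the ratio of their constants, the selectivity factor 1.70, and the excess e is 26.1% with no dependence on the charge of E.

3. In the frozen version, J and L never exchange. Each decays exponentially in the exposure θ, the time integral of [E], with its own constant, and those two losses give an excess f.

4. To find θ, I hold J and L at their charge, so E has a first-order loss a = 0.00845 /s. Its pairing has b = 0.0760 /M/s, twice that step's constant. Its total starting loss rate per unit of E is w, and θ is ln(w/a) divided by b.

5. In south, E starts at 0.0750 M, so w = 0.0142 /s and θ = 6.78 M·s, which gives f = 21.4%.

6. The turn count n is the shuttle constant times the starting lifetime of E, that is, the shuttle constant over w: 0.226 in south. That is less than one turn, so south lies nearer the frozen version.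

7. My rough rule sets the excess n of the way from f to e, which gives 22.5% for south. North has w = 0.0275 /s, n = 0.117, θ = 15.5 M·s and f = 16.3%, so it gets 17.5%. I commit to a fall all the way.

The forecast reads 20%, 19%, 17%, 15%, falls all the way, on the ground that “More E pushes both hands to higher conversion”, and its figures for south and north stand below my two.

The flasks give 22.1%, 21.2%, 19.6% and 17.3%, and the excess falls all the way. In south, E stands at 0.659% of its charge at 12.0 min, and at 120 min the excess is no different. South's count of 0.226 had placed that flask 0.40 percentage points above what it gives. West starts E at 0.100 M, so w = 0.0161 /s, n = 0.199, θ = 8.44 M·s and f = 20.4%. The rule then sets west at 21.5%, and the west flask gives 21.2%.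

The numbers of this flask stand for no real mixture.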